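## Retrosynthetic overview

Assumption: a de novo gibberellin synthesis would take well over 25 steps, so I start from commercial gibberellic acid (GA3). All rings (A/B/C/D and the 19→10 lactone) and every stereocentre except C15 are inherited from GA3.
1. The target is 15-hydroxy-GA1. Disconnect the C15 alcohol to the 15-oxo-16-ene (an α-methylene cyclopentanone), which is reduced last from the exo face.
2. The 15-oxo enone comes from Riley SeO2 allylic oxidation of the exocyclic C16=C17 alkene of GA1.
3. GA1 comes from GA3 by chemoselective saturation of the ring-A Δ1,2 alkene. This must be done first, because once the enone is present it would be reduced far faster than Δ1,2.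
4. No rings are formed in this route.

## Route

**Step 1**
Reactants: 1, gibberellic acid (GA3)
Product: 2, gibberellin A1 (GA1, 1,2-dihydro-GA3)
Conditions: dipotassium azodicarboxylate (KO2C–N=N–CO2K, 10 equiv), AcOH (20 equiv), MeOH, 0 °C → rt; then a second portion of reagents
Reagents that add atoms: none
Why: Diimide, generated in situ from the azodicarboxylate and acid, is a non-catalytic syn H2 donor (diimide reduction). It reduces the unhindered cis-disubstituted Δ1,2 alkene in preference to the hindered 1,1-disubstituted C16=C17 alkene of the bicyclo[3.2.1]octane. The OH groups, the acid and the lactone are untouched, and no new stereocentre forms because C1 and C2 become CH2.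

**Step 2**
Reactants: 2, GA1
Product: 3, 15-oxo-GA1
Conditions: SeO2 (1.5 equiv), 1,4-dioxane, 90 °C, 4 h
Reagents that add atoms: selenium dioxide, O=[Se]=O (the source of the new C15 oxygen)
Why: Riley allylic oxidation proceeds by ene reaction and [2,3]-sigmatropic shift to the C15 allylic alcohol, which is over-oxidised under these forcing conditions to the conjugated α-methylene ketone. Because C15 becomes sp2, the facial question is deferred to Step 3. The saturated 3-OH and the tertiary 13-OH cannot be oxidised by SeO2.

**Step 3**
Reactants: 3, 15-oxo-GA1
Product: 4, gibberellin A72 (15-hydroxy-GA1, the target)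
Conditions: NaBH4 (4 equiv), CeCl3·7H2O (1.5 equiv), MeOH, −78 → 0 °C; then KHSO4 to pH 3–4, EtOAc extraction
Reagents that add atoms: none
Why: Luche reduction (Ce(III)-mediated NaBH4 reduction) attacks the carbonyl in a 1,2-sense and suppresses conjugate reduction of the exocyclic enone. Hydride enters the C/D bicyclo[3.2.1]octane from the less hindered exo face, syn to the one-carbon C14 bridge, as in norbornanone reductions. This places the new C15–OH on the endo face, which is the configuration in the target SMILES. The lactone and the carboxylate survive at ≤0 °C, and the mild acidic work-up leaves the tertiary 13-OH intact.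

## Compound list

| No. | Name | SMILES | Role |
|---|---|---|---|
| 1 | Gibberellic acid (GA3) | C=C1C[C@]23C[C@@]1(O)CC[C@H]2[C@@]12C=C[C@H](O)[C@@](C)(C(=O)O1)[C@H]2[C@@H]3C(=O)O | starting material |
| 2 | Gibberellin A1 (1,2-dihydro-GA3) | C=C1C[C@]23C[C@@]1(O)CC[C@H]2[C@@]12CC[C@H](O)[C@@](C)(C(=O)O1)[C@H]2[C@@H]3C(=O)O | intermediate |
| 3 | 15-Oxo-GA1 | C=C1C(=O)[C@]23C[C@@]1(O)CC[C@H]2[C@@]12CC[C@H](O)[C@@](C)(C(=O)O1)[C@H]2[C@@H]3C(=O)O | intermediate |
| 4 | Gibberellin A72 (15-hydroxy-GA1) | C=C1[C@@H](O)[C@]23C[C@@]1(O)CC[C@H]2[C@@]12CC[C@H](O)[C@@](C)(C(=O)O1)[C@H]2[C@@H]3C(=O)O | target |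

## Totals

- Total steps: 3.
- Longest linear sequence: 3, from GA3.

## Three steps most likely to fail

1. **Step 1 (Δ1,2 versus Δ16 selectivity).** Diimide may partly reduce the exocyclic alkene and give 16,17-dihydro products.
   - Fallback: skip the step and start from commercially supplied GA1. Alternatively, oxidise the 3-OH of GA3 to the 1-en-3-one on the methyl ester, do a Cu–H conjugate reduction, reduce the ketone back to the 3β-alcohol, and hydrolyse the ester.
2. **Step 2 (SeO2 oxidation).** The free acid and the tertiary allylic 13-OH are prone to acid-promoted C/D Wagner–Meerwein rearrangement. Over-oxidation and selenium by-products are also possible.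
   - Fallback: replace the chemical C–H oxidation with a biocatalytic C15 hydroxylation of GA1 (a P450 or fungal whole-cell hydroxylase). Then oxidise the alcohol to the ketone if the reduction in Step 3 is still needed.
3. **Step 3 (C15 facial selectivity and 1,2- versus 1,4-reduction).** The endo:exo alcohol ratio may be poor, or the α-methylene ketone may undergo conjugate reduction or Michael addition of MeOH.
   - Fallback: if the exo-OH epimer predominates, protect the acid as its methyl ester and the 3-OH as its acetate. Invert C15 by Mitsunobu reaction with p-nitrobenzoic acid, then methanolyse the p-nitrobenzoate and remove the protecting groups to give the endo alcohol.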